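## Analysis of the target

The target 27 is a depsidone: two benzene rings joined by a diaryl ether oxygen and by an aryl ester, so that a seven-membered dioxepinone lies between them, and the second ring is also fused to a five-membered hydroxy lactone (a 3-hydroxyphthalide). Ring A is numbered C1 (methoxy), C2 (the only ring hydrogen), C3 (methyl), C4 (ester carbonyl), C5 (ether oxygen) and C6 (hydroxymethyl). Ring B is numbered C1' (ether oxygen), C2' (ester oxygen), C3' (methyl), C4' (free phenol), C5' (lactone carbonyl) and C6' (lactol carbon), and carries no hydrogen. The single stereocentre is the lactol carbon on C6', (R) by CIP analysis; it is a hemiacetal that can open to an aldehyde acid, so it is configurationally labile and has no second stereocentre to relate to. The sensitive groups are the aryl ester of the seven-membered ring (cleaved by hydroxide and alkoxide), the lactol, the phenol, and the benzylic alcohol on C6, which lies between two oxygen-bearing carbons and ionises in acid. The synthesis is hard because the ether between C5 and C1' has four ortho substituents, ring B is hexasubstituted, and base must be avoided once the ester is closed. The strategy rests on ring A: C5 (oxygen) and C6 (carbon) are adjacent, and C6 lies next to the methoxy carbon C1, the pattern left when a nucleophile and an electrophile add across a 3-methoxyaryne.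

## Retrosynthetic reasoning

**27 from 26 and 25.** No skeletal bond is cut; the last two operations concern only the lactol carbon. This centre equilibrates through the open aldehyde acid and cannot be carried through the synthesis, so it is set at the very end. Enzymatic removal of the acetyl groups of diacetate 26 releases 27 without breaking the C–O bond at the stereocentre. 26 comes from racemic lactol 25 by a dynamic kinetic acylation, in which the same lability funnels both enantiomers into one acylal.

**25 from 24.** The lactol hydroxyl is exchanged for methoxyl. The methyl pseudo-ester 24 ties up the aldehyde and the acid of ring B in one group. That group survives hydride reduction and palladium catalysis and is opened by dilute aqueous acid, which leaves the aryl ester alone.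

**24 from 23.** The ester C–O bond between the C4 carbonyl and the C2' oxygen and the bond from C4 to that carbonyl are cut together. This leads back to aryl bromide 23 and a one-carbon carbonyl source. Closing the seven-membered ring by carbonylation means that ring A needs only a halogen at C4. The ring closure also runs under a tertiary amine, not under the hydroxide or alkoxide that a depsidone would not survive. Only the C2' phenol can reach an acyl group on C4; the C4' phenol is para to the ether.

**23 from 22, and 22 from 21.** The hydroxymethyl group is taken back to the carboxylic acid 22. The two phenols and the pseudo-ester of 22 are taken back to the methoxymethyl (MOM) ethers, methyl ester and dimethyl acetal of 21. The order matters. The benzylic alcohol on C6 would be etherified in the alcoholic acid needed to remove the MOM groups, so the unmasking is done while C6 is still a carboxyl and the reduction follows. The acid can then be reduced selectively, because the only other carbonyl at that stage is a lactone.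

**21 from 20.** The C4–Br bond is cut. A halogen next to the aryne carbon would disturb the key step, so bromination comes after the ether is made. It comes before the unmasking so that ring B has no free phenol when the electrophile is present.

**20 from 16, 8 and 17.** This is the key disconnection: the C5–O bond of the diaryl ether and the C6–C bond to the future hydroxymethyl carbon are cut at once. In the forward sense silyl triflate 8 gives aryne 19, phenoxide 18 adds at the carbon meta to methoxy, and the aryl anion ortho to methoxy takes up carbon dioxide 17. The cut is made here because the ether carries four ortho substituents and is the bond least suited to metal-catalysed coupling. An aryne is attacked in the ring plane at a carbon whose other neighbour bears only hydrogen, so the hindrance of 16 matters little. The same event delivers the C6 carbon at the acid oxidation level, which can later be reduced in the presence of esters. The forward reaction has to achieve site-selective addition to the unsymmetrical aryne and carboxylation of the aryl anion before it is protonated or attacks the ring B ester.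

**8 from 1.** The aryne precursor is taken back through silyl carbamate 6 and carbamate 2 to phenol 1. The carbamate and the methoxy group together direct metalation to the carbon between them, which is the carbon that must carry silicon.

**16 from 9.** Ring B is taken back through acetal 14, aldehyde 13 and bromide 11 to ester 9. Each substituent enters at the only position open to it. Bromine enters at the single activated ring carbon of 9. The formyl carbon enters at the last ring C–H, which lies between ester and bromine and is acidic enough for a hindered magnesium amide. The bromine is finally exchanged for the hydroxyl that becomes the ether oxygen. A starting ester that already carried a methyl group at the future aldehyde carbon was not used. That methyl is meta to both oxygens, so its oxidation would need radical halogenation, which the MOM groups do not tolerate.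

## Alternatives that were turned down

**Alternative 1:** Ring B is disconnected at two C–C bonds (ester carbon to silyloxy carbon, acetal carbon to phenol carbon). In the forward sense the bis(silyloxy)furan A2 and the alkynoate A3 undergo a [4+2] cycloaddition, and the oxygen bridge opens to give the hexasubstituted phenol A1.
- For: one operation assembles ring B with three differentiated oxygens from two small pieces. On step economy for ring B it is stronger than the five steps used here.
- Against: it answers ring B only; the crowded ether, ring A and the seven-membered ring are left open. The regiochemistry depends on matching an electron-rich furan with an alkynoate whose β-carbon carries a bulky acetal, and the bridge must open in one direction. A1 has a silyl ether next to the free phenol, so silyl migration between the neighbouring oxygens is likely under base. Aryl silyl ethers also do not survive the desilylating conditions of aryne generation, so the protecting groups would have to be exchanged.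
- Comparison: the chosen strategy spends its risk on the hardest bond and gains a C–C bond with it, and builds ring B by substitutions that each have one possible site.

**Alternative 2:** Ring A is disconnected at the C–C bond between its ester-bearing and methyl-bearing carbons. In the forward sense the aryl triketo ester A5 cyclises under mild base by aldol addition and dehydration to the depside A4. The ether is closed later onto the ring B bromide.
- For: it mirrors the biosynthesis. The ester link is made by simple acylation, the ether closure is intramolecular, and the bromide fixes both the ether site and the position of the depsidone carbonyl. On that last point it is stronger than the chosen route, which has to choose between two ring A positions in its bromination.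
- Against: an aryl ester of a triketo acid has an excellent leaving group, so lactonisation to a pyranone with loss of the phenoxide competes with the aldol path. After aromatisation ring A still needs three selective operations on a base-labile depside: etherification of one phenol, methylation of the other, and hydroxymethylation between them. The ether closure onto a hexasubstituted bromide needs heat and base, conditions under which depsides cleave or rearrange. Ring B must carry an extra bromine, so its preparation is no shorter.
- Comparison: the chosen strategy takes ring A ready-made from a commercial phenol and forms the ether at ambient temperature without a metal.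

**Alternative 3:** Ring A is disconnected at two C–C bonds (methoxy carbon to silyloxymethyl carbon, CH to methyl carbon). In the forward sense the pyranone A7, already fused to the seven-membered ring, reacts with the ketene acetal A8, and decarboxylative aromatisation with loss of an alcohol gives the protected depsidone A6.
- For: every substituent of ring A is fixed by the cycloaddition, and the ether and ester exist before ring A does, so no late substitution on ring A is needed. On regiochemical certainty it is stronger than the chosen route.
- Against: A7 is itself a demanding target. It needs the same crowded C–O bond, made on a pyranone, and a seven-membered lactonisation before the key step. Its diene is deactivated by the aryloxy donor. The cycloaddition needs heat in the presence of an aryl ester and two kinds of acetal. The hexasubstituted ring B phenol is still required, so the sequence is the longest of the four.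
- Comparison: the chosen strategy accepts one regiochemical question on ring A in exchange for a much shorter route and commercial starting materials for both rings.

Key step: step 9

Assumption: the lactol carbon is taken to be configurationally labile through ring–chain tautomerism, so the (R) configuration is fixed only in step 15 and released in the last step under neutral, base-free conditions, and 27 is assumed to hold its configuration when kept cold, dry and free of base.

## Route

Step 1
Reactants: 1 3-methoxy-5-methylphenol
Product: 2 3-methoxy-5-methylphenyl N-isopropylcarbamate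
Conditions: i-PrNCO, Et3N (cat.), CH2Cl2, rt
Reagents that add atoms: isopropyl isocyanate CC(C)N=C=O
Why: Amine-catalysed addition of the phenol to the isocyanate (carbamoylation) should give the carbamate, a directing group for metalation that can be removed later under mild conditions.

Step 2
Reactants: 2 3-methoxy-5-methylphenyl N-isopropylcarbamate
Product: 6 3-methoxy-5-methyl-2-(trimethylsilyl)phenyl N-isopropylcarbamate, via N-silyl carbamate 3 (not isolated), via aryllithium 4 (not isolated), via bis-silyl carbamate 5 (not isolated)
Conditions: TBSOTf, TMEDA, Et2O, 0 °C to rt; then n-BuLi, TMEDA, −78 °C; then TMSCl, −78 °C to rt; aq. NaHSO4 work-up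
Reagents that add atoms: chlorotrimethylsilane C[Si](C)(C)Cl
Why: Silylation on nitrogen masks the N–H, and directed ortho-metalation then takes place at the carbon between the carbamate and the methoxy group, the only position activated by both; chlorotrimethylsilane traps the aryllithium and the acidic work-up removes the N-silyl group.

Step 3
Reactants: 6 3-methoxy-5-methyl-2-(trimethylsilyl)phenyl N-isopropylcarbamate
Product: 8 3-methoxy-5-methyl-2-(trimethylsilyl)phenyl trifluoromethanesulfonate, via silylphenol 7 (not isolated)
Conditions: Et2NH, DBU, MeCN, 40 °C; then PhNTf2, rt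
Reagents that add atoms: N-phenylbis(trifluoromethanesulfonimide) O=S(=O)(N(c1ccccc1)S(=O)(=O)C(F)(F)F)C(F)(F)F
Why: The carbamate is cleaved by E1cB loss of isopropyl isocyanate, which the amine traps as a urea, and the phenoxide is triflated in the same flask; this is the standard way to an ortho-silylaryl triflate.

Step 4
Reactants: 9 methyl 2,4-dihydroxy-3-methylbenzoate
Product: 10 methyl 5-bromo-2,4-dihydroxy-3-methylbenzoate
Conditions: NBS, MeCN, 0 °C
Reagents that add atoms: N-bromosuccinimide O=C1CCC(=O)N1Br
Why: Electrophilic aromatic bromination; C5 is ortho to one hydroxyl and para to the other, whereas the remaining C–H is meta to both and ortho to the ester, so only C5 should react.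

Step 5
Reactants: 10 methyl 5-bromo-2,4-dihydroxy-3-methylbenzoate
Product: 11 methyl 5-bromo-2,4-bis(methoxymethoxy)-3-methylbenzoate
Conditions: NaH, MOMCl, DMF, 0 °C to rt
Reagents that add atoms: chloromethyl methyl ether COCCl
Why: Williamson-type O-alkylation of both phenoxides; NaH is used so that the hydroxyl hydrogen-bonded to the ester is also deprotonated.

Step 6
Reactants: 11 methyl 5-bromo-2,4-bis(methoxymethoxy)-3-methylbenzoate
Product: 13 methyl 3-bromo-2-formyl-4,6-bis(methoxymethoxy)-5-methylbenzoate, via arylmagnesium chloride 12 (not isolated)
Conditions: TMPMgCl·LiCl, THF, −20 °C; then DMF, −20 °C to rt; aq. NH4Cl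
Reagents that add atoms: N,N-dimethylformamide CN(C)C=O
Why: Directed magnesiation with the hindered magnesium amide removes the only ring hydrogen, which is acidified by the flanking ester and bromine; the base neither attacks the ester nor exchanges the bromine, and DMF formylates the arylmagnesium. The low temperature is meant to keep the ortho-bromo arylmagnesium from eliminating.

Step 7
Reactants: 13 methyl 3-bromo-2-formyl-4,6-bis(methoxymethoxy)-5-methylbenzoate
Product: 14 methyl 3-bromo-2-(dimethoxymethyl)-4,6-bis(methoxymethoxy)-5-methylbenzoate
Conditions: HC(OMe)3, MeOH, PPTS (cat.), rt; Et3N quench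
Reagents that add atoms: trimethyl orthoformate COC(OC)OC; methanol CO
Why: Acid-catalysed acetalisation driven by the orthoformate; the weak acid at ambient temperature should leave the aryl MOM ethers and the hindered methyl ester untouched and stop at the open-chain acetal.

Step 8
Reactants: 14 methyl 3-bromo-2-(dimethoxymethyl)-4,6-bis(methoxymethoxy)-5-methylbenzoate
Product: 16 methyl 2-(dimethoxymethyl)-3-hydroxy-4,6-bis(methoxymethoxy)-5-methylbenzoate, via aryl pinacol boronate 15 (not isolated)
Conditions: Pd(OAc)2, SPhos, B2pin2, KOAc, 1,4-dioxane, 90 °C; then 30% aq. H2O2, aq. NaOH, THF, 0 °C; work-up at pH 7–8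
Reagents that add atoms: hydrogen peroxide OO
Why: Miyaura borylation with a biaryl phosphine suited to di-ortho-substituted aryl bromides, then oxidation of the C–B bond with alkaline peroxide at the same carbon. The phenol next to the acetal is released in basic medium, where it is stable, and is used without acidic chromatography.

Step 9
Reactants: 16 methyl 2-(dimethoxymethyl)-3-hydroxy-4,6-bis(methoxymethoxy)-5-methylbenzoate; 8 3-methoxy-5-methyl-2-(trimethylsilyl)phenyl trifluoromethanesulfonate; 17 carbon dioxide
Product: 20 2-[2-(dimethoxymethyl)-3-(methoxycarbonyl)-4,6-bis(methoxymethoxy)-5-methylphenoxy]-6-methoxy-4-methylbenzoic acid, via potassium phenoxide 18 (not isolated), via 3-methoxy-5-methylbenzyne 19 (not isolated)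
Conditions: KH, THF, 0 °C; then 18-crown-6, KF, CO2 (1 atm), 8 added over 2 h, 0 °C to rt; cold aq. citric acid work-up (pH 4)
Reagents that add atoms: none
Why: Proposed new method: Fluoride attacks the trimethylsilyl group of 8 and the neighbouring triflate leaves, giving aryne 19 slowly and at low concentration. The crown-complexed phenoxide 18 adds to the aryne carbon remote from methoxy, because the methoxy group distorts the aryne so that this carbon is the more electrophilic one and the developing aryl anion sits next to the inductively stabilising oxygen. The aryl anion is then carboxylated by dissolved 17; the phenol was deprotonated beforehand with KH, so no O–H or N–H acid is left to protonate it. The closest known reaction types are the O-arylation of phenols by arynes from silylaryl triflates and the three-component coupling of arynes, amines or imines and carbon dioxide to anthranilic acid derivatives; the use of a phenoxide as the nucleophile in the three-component mode is the new element, and no ring closes and no stereocentre forms. The step needs site selectivity on the aryne, which the methoxy group secures, and the attacked carbon has only a hydrogen-bearing neighbour on its other side, so the hexasubstituted phenoxide meets little hindrance. It also needs carboxylation to outrun attack of the aryl anion on ring B, which is why the aldehyde is masked as the acetal and the ester sits where only a seven-membered transition state could reach it. Reversible carbonate formation between 18 and 17 lowers the concentration of free phenoxide, but the free phenoxide remains the stronger nucleophile.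

Step 10
Reactants: 20 2-[2-(dimethoxymethyl)-3-(methoxycarbonyl)-4,6-bis(methoxymethoxy)-5-methylphenoxy]-6-methoxy-4-methylbenzoic acid
Product: 21 3-bromo-2-[2-(dimethoxymethyl)-3-(methoxycarbonyl)-4,6-bis(methoxymethoxy)-5-methylphenoxy]-6-methoxy-4-methylbenzoic acid
Conditions: NBS (1.05 equiv), MeCN, 0 °C, dark
Reagents that add atoms: N-bromosuccinimide O=C1CCC(=O)N1Br
Why: Electrophilic aromatic bromination under non-acidic conditions that spare the MOM ethers and the acetal; ring B has no free position. On ring A, C4 is para to methoxy, the stronger of the two oxygen donors, and is therefore expected to be preferred over C2; the carboxyl group is meta to both sites and does not bias the choice.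

Step 11
Reactants: 21 3-bromo-2-[2-(dimethoxymethyl)-3-(methoxycarbonyl)-4,6-bis(methoxymethoxy)-5-methylphenoxy]-6-methoxy-4-methylbenzoic acid
Product: 22 racemic 3-bromo-2-[(5,7-dihydroxy-3-methoxy-6-methyl-1-oxo-1,3-dihydro-2-benzofuran-4-yl)oxy]-6-methoxy-4-methylbenzoic acid
Conditions: 3 M HCl in MeOH, 45 °C
Reagents that add atoms: none
Why: Acidic methanol removes both MOM groups by transacetalisation. It also turns the acetal and methyl ester pair into the cyclic methyl pseudo-ester, the classical acid-promoted change of a normal into a pseudo ester, by attack of the ester carbonyl on the benzylic oxocarbenium ion and loss of the ester methyl. The ring A acid has two ortho substituents and should neither esterify nor lactonise under these conditions.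

Step 12
Reactants: 22 racemic 3-bromo-2-[(5,7-dihydroxy-3-methoxy-6-methyl-1-oxo-1,3-dihydro-2-benzofuran-4-yl)oxy]-6-methoxy-4-methylbenzoic acid
Product: 23 racemic 4-[2-bromo-6-(hydroxymethyl)-5-methoxy-3-methylphenoxy]-5,7-dihydroxy-3-methoxy-6-methyl-2-benzofuran-1(3H)-one
Conditions: BH3·SMe2 (excess), THF, 0 °C to rt; MeOH quench
Reagents that add atoms: none
Why: Chemoselective borane reduction: the carboxylic acid reacts through its acyloxyborane much faster than the lactone does. The phenols only form borates that the methanol quench cleaves; the aryl bromide and the acetal carbon are inert.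

Step 13
Reactants: 23 racemic 4-[2-bromo-6-(hydroxymethyl)-5-methoxy-3-methylphenoxy]-5,7-dihydroxy-3-methoxy-6-methyl-2-benzofuran-1(3H)-one
Product: 24 racemic 4-hydroxy-11-(hydroxymethyl)-1,10-dimethoxy-5,8-dimethyl-1H-isobenzofuro[4,5-b][1,4]benzodioxepine-3,7-dione
Conditions: Pd(OAc)2 (5 mol%), Xantphos (6 mol%), CO (1 atm), Et3N, toluene/1,4-dioxane (0.01 M), 90 °C
Reagents that add atoms: carbon monoxide [C-]#[O+]
Why: Palladium-catalysed carbonylative lactonisation (intramolecular aryloxycarbonylation): zerovalent palladium inserts into the C–Br bond, CO inserts, and the phenol ortho to the ether oxygen captures the acylpalladium, closing the seven-membered lactone. The other phenol is para to the ether and cannot reach, and high dilution should suppress intermolecular acylation of the primary alcohol.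

Step 14
Reactants: 24 racemic 4-hydroxy-11-(hydroxymethyl)-1,10-dimethoxy-5,8-dimethyl-1H-isobenzofuro[4,5-b][1,4]benzodioxepine-3,7-dione
Product: 25 racemic 1,4-dihydroxy-11-(hydroxymethyl)-10-methoxy-5,8-dimethyl-1H-isobenzofuro[4,5-b][1,4]benzodioxepine-3,7-dione
Conditions: 1 M aq. H2SO4/1,4-dioxane (1:3), 45 °C
Reagents that add atoms: water O
Why: Acid-catalysed hydrolysis of the pseudo-ester through the phthalidyl oxocarbenium ion should give the lactol, while the aryl ester hydrolyses far more slowly. A non-nucleophilic acid in water avoids substitution at the benzylic alcohol; the stereocentre forms as the racemate.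

Step 15
Reactants: 25 racemic 1,4-dihydroxy-11-(hydroxymethyl)-10-methoxy-5,8-dimethyl-1H-isobenzofuro[4,5-b][1,4]benzodioxepine-3,7-dione
Product: 26 (1R)-1-acetoxy-11-(acetoxymethyl)-4-hydroxy-10-methoxy-5,8-dimethyl-1H-isobenzofuro[4,5-b][1,4]benzodioxepine-3,7-dione
Conditions: immobilised Candida antarctica lipase B, vinyl acetate, Et3N (cat.), THF/toluene, 40 °C
Reagents that add atoms: vinyl acetate C=COC(C)=O
Why: Lipase-catalysed dynamic kinetic resolution by acyl transfer: the lactol epimerises through the open aldehyde carboxylate under the catalytic amine while the enzyme acylates one enantiomer. By the empirical size rule for cyclic benzylic carbinols (fused arene large, ring oxygen medium) this is expected to be the (R)-lactol, so the enzyme sets the stereocentre. The primary alcohol is acetylated as well, and the hydrogen-bonded phenol is not a lipase substrate.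

Step 16
Reactants: 26 (1R)-1-acetoxy-11-(acetoxymethyl)-4-hydroxy-10-methoxy-5,8-dimethyl-1H-isobenzofuro[4,5-b][1,4]benzodioxepine-3,7-dione
Product: 27 (1R)-1,4-dihydroxy-11-(hydroxymethyl)-10-methoxy-5,8-dimethyl-1H-isobenzofuro[4,5-b][1,4]benzodioxepine-3,7-dione
Conditions: immobilised Candida antarctica lipase B, n-BuOH, t-BuOMe/THF, 25 °C
Reagents that add atoms: none
Why: Lipase-catalysed alcoholysis removes both acetyl groups by attack at the acyl carbon, so the C–O bond at the stereocentre stays intact and the (R)-lactol should be released with retention. The conditions are neutral and free of base, which protects both the aryl ester and the configuration.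

## Compound list

1 | 3-methoxy-5-methylphenol | COc1cc(C)cc(O)c1 | starting material
2 | 3-methoxy-5-methylphenyl N-isopropylcarbamate | COc1cc(C)cc(OC(=O)NC(C)C)c1 | intermediate
3 | 3-methoxy-5-methylphenyl N-(tert-butyldimethylsilyl)-N-isopropylcarbamate | COc1cc(C)cc(OC(=O)N(C(C)C)[Si](C)(C)C(C)(C)C)c1 | intermediate (not isolated)
4 | 2-lithio derivative of 3 (lithium between carbamate and methoxy) | COc1cc(C)cc(OC(=O)N(C(C)C)[Si](C)(C)C(C)(C)C)c1[Li] | intermediate (not isolated)
5 | 3-methoxy-5-methyl-2-(trimethylsilyl)phenyl N-(tert-butyldimethylsilyl)-N-isopropylcarbamate | COc1cc(C)cc(OC(=O)N(C(C)C)[Si](C)(C)C(C)(C)C)c1[Si](C)(C)C | intermediate (not isolated)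
6 | 3-methoxy-5-methyl-2-(trimethylsilyl)phenyl N-isopropylcarbamate | COc1cc(C)cc(OC(=O)NC(C)C)c1[Si](C)(C)C | intermediate
7 | 3-methoxy-5-methyl-2-(trimethylsilyl)phenol | COc1cc(C)cc(O)c1[Si](C)(C)C | intermediate (not isolated)
8 | 3-methoxy-5-methyl-2-(trimethylsilyl)phenyl trifluoromethanesulfonate (aryne precursor) | COc1cc(C)cc(OS(=O)(=O)C(F)(F)F)c1[Si](C)(C)C | intermediate
9 | methyl 2,4-dihydroxy-3-methylbenzoate | COC(=O)c1ccc(O)c(C)c1O | starting material
10 | methyl 5-bromo-2,4-dihydroxy-3-methylbenzoate | COC(=O)c1cc(Br)c(O)c(C)c1O | intermediate
11 | methyl 5-bromo-2,4-bis(methoxymethoxy)-3-methylbenzoate | COCOc1c(C)c(OCOC)c(Br)cc1C(=O)OC | intermediate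
12 | chloro[2-bromo-6-(methoxycarbonyl)-3,5-bis(methoxymethoxy)-4-methylphenyl]magnesium | COCOc1c(C)c(OCOC)c(Br)c([Mg]Cl)c1C(=O)OC | intermediate (not isolated)
13 | methyl 3-bromo-2-formyl-4,6-bis(methoxymethoxy)-5-methylbenzoate | COCOc1c(C)c(OCOC)c(Br)c(C=O)c1C(=O)OC | intermediate
14 | methyl 3-bromo-2-(dimethoxymethyl)-4,6-bis(methoxymethoxy)-5-methylbenzoate | COCOc1c(C)c(OCOC)c(Br)c(C(OC)OC)c1C(=O)OC | intermediate
15 | methyl 2-(dimethoxymethyl)-4,6-bis(methoxymethoxy)-5-methyl-3-(4,4,5,5-tetramethyl-1,3,2-dioxaborolan-2-yl)benzoate | COCOc1c(C)c(OCOC)c(B2OC(C)(C)C(C)(C)O2)c(C(OC)OC)c1C(=O)OC | intermediate (not isolated)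
16 | methyl 2-(dimethoxymethyl)-3-hydroxy-4,6-bis(methoxymethoxy)-5-methylbenzoate (ring B phenol) | COCOc1c(C)c(OCOC)c(O)c(C(OC)OC)c1C(=O)OC | intermediate
17 | carbon dioxide | O=C=O | starting material
18 | potassium 2-(dimethoxymethyl)-3-(methoxycarbonyl)-4,6-bis(methoxymethoxy)-5-methylphenoxide | COCOc1c(C)c(OCOC)c([O-])c(C(OC)OC)c1C(=O)OC.[K+] | intermediate (not isolated)
19 | 3-methoxy-5-methylbenzyne | COC1=CC(C)=CC#C1 | intermediate (not isolated)
20 | 2-[2-(dimethoxymethyl)-3-(methoxycarbonyl)-4,6-bis(methoxymethoxy)-5-methylphenoxy]-6-methoxy-4-methylbenzoic acid | COc1cc(C)cc(Oc2c(OCOC)c(C)c(OCOC)c(C(=O)OC)c2C(OC)OC)c1C(=O)O | intermediate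
21 | 3-bromo-2-[2-(dimethoxymethyl)-3-(methoxycarbonyl)-4,6-bis(methoxymethoxy)-5-methylphenoxy]-6-methoxy-4-methylbenzoic acid | COc1cc(C)c(Br)c(Oc2c(OCOC)c(C)c(OCOC)c(C(=O)OC)c2C(OC)OC)c1C(=O)O | intermediate
22 | racemic 3-bromo-2-[(5,7-dihydroxy-3-methoxy-6-methyl-1-oxo-1,3-dihydro-2-benzofuran-4-yl)oxy]-6-methoxy-4-methylbenzoic acid | COc1cc(C)c(Br)c(Oc2c(O)c(C)c(O)c3c2C(OC)OC3=O)c1C(=O)O | intermediate
23 | racemic 4-[2-bromo-6-(hydroxymethyl)-5-methoxy-3-methylphenoxy]-5,7-dihydroxy-3-methoxy-6-methyl-2-benzofuran-1(3H)-one | COc1cc(C)c(Br)c(Oc2c(O)c(C)c(O)c3c2C(OC)OC3=O)c1CO | intermediate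
24 | racemic 4-hydroxy-11-(hydroxymethyl)-1,10-dimethoxy-5,8-dimethyl-1H-isobenzofuro[4,5-b][1,4]benzodioxepine-3,7-dione (depsidone methyl pseudo-ester) | COc1cc(C)c2c(c1CO)Oc1c(c(C)c(O)c3c1C(OC)OC3=O)OC2=O | intermediate
25 | racemic 1,4-dihydroxy-11-(hydroxymethyl)-10-methoxy-5,8-dimethyl-1H-isobenzofuro[4,5-b][1,4]benzodioxepine-3,7-dione (racemic lactol) | COc1cc(C)c2c(c1CO)Oc1c(c(C)c(O)c3c1C(O)OC3=O)OC2=O | intermediate
26 | (1R)-1-acetoxy-11-(acetoxymethyl)-4-hydroxy-10-methoxy-5,8-dimethyl-1H-isobenzofuro[4,5-b][1,4]benzodioxepine-3,7-dione | COc1cc(C)c2c(c1COC(C)=O)Oc1c(c(C)c(O)c3c1[C@H](OC(C)=O)OC3=O)OC2=O | intermediate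
27 | (1R)-1,4-dihydroxy-11-(hydroxymethyl)-10-methoxy-5,8-dimethyl-1H-isobenzofuro[4,5-b][1,4]benzodioxepine-3,7-dione | COc1cc(C)c2c(c1CO)Oc1c(c(C)c(O)c3c1[C@H](O)OC3=O)OC2=O | target

## Step count and least certain steps

Total step count: 16. Longest linear sequence: 13 steps (9 to 27 through steps 4 to 16); the aryne precursor branch (steps 1 to 3) joins at step 9.

**Step 9 (key step, proposed new method).** The most likely failure is loss of the aryl anion before carboxylation: protonation by adventitious acid or by the solvent would give the uncarboxylated diaryl ether. The phenoxide may also be held as its carbonate under 17, so that the aryne is consumed in other ways. Phenoxides have not been established as the nucleophile in this three-component mode, and 18 is very hindered. The fallback uses known chemistry and sets out from 16. The commercial arene 1-fluoro-3-methoxy-5-methylbenzene F1 is lithiated between fluorine and methoxy (n-BuLi, THF, −78 °C) and formylated with DMF to 2-fluoro-6-methoxy-4-methylbenzaldehyde F2, whose activated fluoride is then displaced by 16 in a nucleophilic aromatic substitution (Cs2CO3, DMSO, 90 °C). This gives the diaryl ether aldehyde methyl 2-(dimethoxymethyl)-3-(2-formyl-3-methoxy-5-methylphenoxy)-4,6-bis(methoxymethoxy)-5-methylbenzoate F3, and Pinnick oxidation (NaClO2, NaH2PO4, 2-methylbut-2-ene, t-BuOH/H2O) returns to the route at 20.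

**Step 10.** The most likely failure is bromination at C2 in place of C4. Both positions lie between the methyl group and an oxygen-bearing carbon, and the electronic preference for the position para to methoxy is modest. C4 is also shielded by the ortho substituents of the twisted ring B. The fallback sets out from 20 and uses the wrong isomer as a blocking group. Bromination under the conditions of step 10 is then taken to give the C2 bromide 3-bromo-6-[2-(dimethoxymethyl)-3-(methoxycarbonyl)-4,6-bis(methoxymethoxy)-5-methylphenoxy]-2-methoxy-4-methylbenzoic acid F4, which is iodinated at the one remaining ring hydrogen (NIS, MeCN) to the bromo iodo acid F5. Unmasking and reduction as in steps 11 and 12 give the bromo iodo pseudo-ester acid F6 and then the bromo iodo benzylic alcohol F7. Carbonylative lactonisation at 50 °C, where only the C–I bond undergoes oxidative addition, gives the C2-bromo depsidone pseudo-ester F8, and hydrogenolysis of its bromide (H2, Pd/C, Et3N, EtOAc) comes back to the route at 24.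

**Step 8.** The most likely failure is slow oxidative addition and protodebromination at the bromide of 14, which is flanked by a MOM ether and the acetal. The fallback changes the order of events and sets out from 11. The unhindered bromide of 11 is borylated and oxidised under the reagents of step 8, through methyl 2,4-bis(methoxymethoxy)-3-methyl-5-(4,4,5,5-tetramethyl-1,3,2-dioxaborolan-2-yl)benzoate F9 to methyl 5-hydroxy-2,4-bis(methoxymethoxy)-3-methylbenzoate F10, a phenol whose only free ortho position is the last ring C–H. The phenol then directs a Casnati–Skattebøl ortho-formylation (MgCl2, Et3N, paraformaldehyde, THF, reflux) to methyl 2-formyl-3-hydroxy-4,6-bis(methoxymethoxy)-5-methylbenzoate F11, and acetalisation as in step 7 comes back to the route at 16.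

**Step 13.** The most likely failure is intermolecular acylation of the free primary alcohol by the acylpalladium, which would give oligomers, made worse by slow oxidative addition at a bromide with two ortho substituents. The fallback sets out from 22 and carbonylates before the alcohol exists. The same palladium conditions applied to acid 22 give the depsidone acid, racemic 4-hydroxy-1,10-dimethoxy-5,8-dimethyl-3,7-dioxo-1H-isobenzofuro[4,5-b][1,4]benzodioxepine-11-carboxylic acid F12, whose carboxyl is then reduced with BH3·SMe2, which attacks an acid faster than an aryl ester or a lactone. The route is rejoined at 24.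

**Step 15.** The most likely failure is insufficient or opposite enantioselection by the enzyme, or slow epimerisation of the lactol, so that 26 is formed with low enantiomeric purity. No lipase has been matched to this lactol, and the sense is predicted only by analogy. The fallback sets out from 25 and replaces the enzymatic resolution by a physical one. Preparative chromatography of 25 on a chiral stationary phase at low temperature delivers 27 directly, so the route is rejoined at 27. The unwanted (1S)-lactol F13 is returned to racemic 25 with a catalytic amount of Et3N and separated again.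

## Further compounds

F1 | step 9 | 1-fluoro-3-methoxy-5-methylbenzene | COc1cc(C)cc(F)c1
F2 | step 9 | 2-fluoro-6-methoxy-4-methylbenzaldehyde | COc1cc(C)cc(F)c1C=O
F3 | step 9 | methyl 2-(dimethoxymethyl)-3-(2-formyl-3-methoxy-5-methylphenoxy)-4,6-bis(methoxymethoxy)-5-methylbenzoate | COc1cc(C)cc(Oc2c(OCOC)c(C)c(OCOC)c(C(=O)OC)c2C(OC)OC)c1C=O
F4 | step 10 | 3-bromo-6-[2-(dimethoxymethyl)-3-(methoxycarbonyl)-4,6-bis(methoxymethoxy)-5-methylphenoxy]-2-methoxy-4-methylbenzoic acid | COc1c(Br)c(C)cc(Oc2c(OCOC)c(C)c(OCOC)c(C(=O)OC)c2C(OC)OC)c1C(=O)O
F5 | step 10 | 3-bromo-6-[2-(dimethoxymethyl)-3-(methoxycarbonyl)-4,6-bis(methoxymethoxy)-5-methylphenoxy]-5-iodo-2-methoxy-4-methylbenzoic acid | COc1c(Br)c(C)c(I)c(Oc2c(OCOC)c(C)c(OCOC)c(C(=O)OC)c2C(OC)OC)c1C(=O)O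
F6 | step 10 | racemic 3-bromo-6-[(5,7-dihydroxy-3-methoxy-6-methyl-1-oxo-1,3-dihydro-2-benzofuran-4-yl)oxy]-5-iodo-2-methoxy-4-methylbenzoic acid | COc1c(Br)c(C)c(I)c(Oc2c(O)c(C)c(O)c3c2C(OC)OC3=O)c1C(=O)O
F7 | step 10 | racemic 4-[4-bromo-6-(hydroxymethyl)-2-iodo-5-methoxy-3-methylphenoxy]-5,7-dihydroxy-3-methoxy-6-methyl-2-benzofuran-1(3H)-one | COc1c(Br)c(C)c(I)c(Oc2c(O)c(C)c(O)c3c2C(OC)OC3=O)c1CO
F8 | step 10 | racemic 9-bromo-4-hydroxy-11-(hydroxymethyl)-1,10-dimethoxy-5,8-dimethyl-1H-isobenzofuro[4,5-b][1,4]benzodioxepine-3,7-dione | COc1c(Br)c(C)c2c(c1CO)Oc1c(c(C)c(O)c3c1C(OC)OC3=O)OC2=O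
F9 | step 8 | methyl 2,4-bis(methoxymethoxy)-3-methyl-5-(4,4,5,5-tetramethyl-1,3,2-dioxaborolan-2-yl)benzoate | COCOc1c(C)c(OCOC)c(B2OC(C)(C)C(C)(C)O2)cc1C(=O)OC
F10 | step 8 | methyl 5-hydroxy-2,4-bis(methoxymethoxy)-3-methylbenzoate | COCOc1c(C)c(OCOC)c(O)cc1C(=O)OC
F11 | step 8 | methyl 2-formyl-3-hydroxy-4,6-bis(methoxymethoxy)-5-methylbenzoate | COCOc1c(C)c(OCOC)c(O)c(C=O)c1C(=O)OC
F12 | step 13 | racemic 4-hydroxy-1,10-dimethoxy-5,8-dimethyl-3,7-dioxo-1H-isobenzofuro[4,5-b][1,4]benzodioxepine-11-carboxylic acid | COc1cc(C)c2c(c1C(=O)O)Oc1c(c(C)c(O)c3c1C(OC)OC3=O)OC2=O
F13 | step 15 | (1S)-1,4-dihydroxy-11-(hydroxymethyl)-10-methoxy-5,8-dimethyl-1H-isobenzofuro[4,5-b][1,4]benzodioxepine-3,7-dione | COc1cc(C)c2c(c1CO)Oc1c(c(C)c(O)c3c1[C@@H](O)OC3=O)OC2=O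
A1 | alternative 1 | ethyl 2-(diethoxymethyl)-3-hydroxy-4,6-bis(tert-butyldimethylsilyloxy)-5-methylbenzoate | CCOC(=O)c1c(O[Si](C)(C)C(C)(C)C)c(C)c(O[Si](C)(C)C(C)(C)C)c(O)c1C(OCC)OCC
A2 | alternative 1 | 2,4-bis(tert-butyldimethylsilyloxy)-3-methylfuran | CC(C)(C)[Si](C)(C)Oc1occ(O[Si](C)(C)C(C)(C)C)c1C
A3 | alternative 1 | ethyl 4,4-diethoxybut-2-ynoate | CCOC(=O)C#CC(OCC)OCC
A4 | alternative 2 | 2-bromo-3-(dimethoxymethyl)-4-(methoxycarbonyl)-5-(methoxymethoxy)-6-methylphenyl 2,4-dihydroxy-6-methylbenzoate | Cc1cc(O)cc(O)c1C(=O)Oc1c(Br)c(C(OC)OC)c(C(=O)OC)c(OCOC)c1C
A5 | alternative 2 | 2-bromo-3-(dimethoxymethyl)-4-(methoxycarbonyl)-5-(methoxymethoxy)-6-methylphenyl 3,5,7-trioxooctanoate | CC(=O)CC(=O)CC(=O)CC(=O)Oc1c(Br)c(C(OC)OC)c(C(=O)OC)c(OCOC)c1C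
A6 | alternative 3 | depsidone with silyloxymethyl on ring A and methyl ester, dimethyl acetal and MOM ether on ring B | COc1cc(C)c2c(c1CO[Si](C)(C)C(C)(C)C)Oc1c(c(C)c(OCOC)c(C(=O)OC)c1C(OC)OC)OC2=O
A7 | alternative 3 | 3-(tert-butyldimethylsilyloxymethyl)-6-methyl-2-pyranone fused at its C4 (oxygen) and C5 (carbonyl) to the seven-membered dioxepinone of ring B | CC1=C2C(=O)Oc3c(C)c(OCOC)c(C(=O)OC)c(C(OC)OC)c3OC2=C(CO[Si](C)(C)C(C)(C)C)C(=O)O1
A8 | alternative 3 | 1,1-dimethoxyethene | C=C(OC)OC
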